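**Retrosynthetic overview**
1. The last step joins two fragments and makes the C3–C4 bond, the quaternary centre C3, the (E)-C4=C5 alkene and the C6 centre at once: a chiral-biphenol-catalysed allylation of enal sulfonylhydrazone 36 by (Z)-allylboronate 13, followed by loss of N2 from the allylic diazene.
2. Boronate 13 comes from nickel-catalysed 1,4-hydroboration of a dienyl side chain, installed with C1′ by cuprate addition/enolate alkylation of (S)-3,4-dimethylcyclohexenone.
3. The only ring is made first, by an organocatalytic Michael/aldol sequence from propanal and methyl vinyl ketone.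
4. Hydrazone 36 comes from an (E)-enal made by carboalumination of alkyne 31, itself from iodide 27 and a propargyl unit.
5. C9, C10 and C13 all come from one organocatalytic desymmetrisation of meso-2,3-dimethylsuccinic anhydride; lactol 19 is used twice (core, and C13 arm after Wolff–Kishner reduction) and the two pieces are joined by a Wittig reaction.

Assumption: locants follow the name (3S,4E,6R,9R,10S,13R)-3,6,9,10,13,14-hexamethyl-3-{2-[(1S,3S)-2,2,3-trimethyl-6-methylidenecyclohexyl]ethyl}pentadeca-1,4-diene (ring carbons primed); Me2CuLi, HBpin and the catalysts are bought or made beforehand and not counted as steps.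

**Route**

Step 1
Reactants: 1 methyl vinyl ketone; 2 vinylmagnesium bromide
Product: 3 3-methylpenta-1,4-dien-3-ol
Conditions: THF, −78 → 0 °C; aq. NH4Cl
Reagents that add atoms: none
Why: Grignard 1,2-addition to the ketone gives the achiral divinyl carbinol.

Step 2
Reactants: 3 3-methylpenta-1,4-dien-3-ol
Product: 4 (3E)-5-bromo-3-methylpenta-1,3-diene
Conditions: PBr3, pyridine (cat.), Et2O, −10 °C
Reagents that add atoms: phosphorus tribromide BrP(Br)Br
Why: SN2′ bromination with allylic transposition gives the primary dienyl bromide (E major); the minor Z isomer is tolerable because this double bond is consumed in step 7.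

Step 3
Reactants: 5 propanal; 1 methyl vinyl ketone
Product: 7 (4S)-4-methylcyclohex-2-en-1-one, via (2S)-2-methyl-5-oxohexanal 6 (not isolated)
Conditions: (R)-α,α-diphenylprolinol methyl ether (5 mol %), ethyl 3,4-dihydroxybenzoate (20 mol %), neat, 4 °C; evaporate; then LiOH, i-PrOH, rt
Reagents that add atoms: none
Why: Enamine-catalysed asymmetric Michael addition sets the first ring stereocentre (C3′) by attack on the unshielded enamine face, and the intramolecular aldol condensation then closes the ring without touching it.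

Step 4
Reactants: 7 (4S)-4-methylcyclohex-2-en-1-one
Product: 9 (4S)-3,4-dimethylcyclohex-2-en-1-one, via lithium enolate 8 (not isolated)
Conditions: Me2CuLi, Et2O, −78 → −40 °C; then PhS(Cl)=N-t-Bu, THF, −78 °C
Reagents that add atoms: lithium dimethylcuprate [Li+].C[Cu-]C
Why: Cuprate conjugate addition followed by one-pot Mukaiyama dehydrogenation of the enolate with the sulfinimidoyl chloride restores the enone with the new β-methyl; the C4 centre is untouched.

Step 5
Reactants: 9 (4S)-3,4-dimethylcyclohex-2-en-1-one; 4 (3E)-5-bromo-3-methylpenta-1,3-diene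
Product: 11 (2R,4S)-3,3,4-trimethyl-2-[(2E)-3-methylpenta-2,4-dien-1-yl]cyclohexan-1-one, via lithium enolate 10 (not isolated)
Conditions: Me2CuLi, Et2O, 0 °C; then 4, HMPA–THF, −30 → 0 °C
Reagents that add atoms: lithium dimethylcuprate [Li+].C[Cu-]C
Why: Conjugate addition builds the gem-dimethyl carbon and a regiodefined enolate; axial alkylation anti to the pseudo-axial C3 methyl, with the C4 methyl equatorial, gives the 2,4-trans ketone and so sets C1′.

Step 6
Reactants: 11 (2R,4S)-3,3,4-trimethyl-2-[(2E)-3-methylpenta-2,4-dien-1-yl]cyclohexan-1-one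
Product: 12 (1S,3S)-2,2,3-trimethyl-6-methylidene-1-[(2E)-3-methylpenta-2,4-dien-1-yl]cyclohexane
Conditions: Zn, CH2Br2, TiCl4, THF–CH2Cl2, 0 °C → rt
Reagents that add atoms: dibromomethane BrCBr
Why: Takai–Lombardo methylenation is non-basic, so the hindered ketone is converted without epimerising the adjacent C1′ centre.

Step 7
Reactants: 12 (1S,3S)-2,2,3-trimethyl-6-methylidene-1-[(2E)-3-methylpenta-2,4-dien-1-yl]cyclohexane
Product: 13 4,4,5,5-tetramethyl-2-{(2Z)-3-methyl-5-[(1S,3S)-2,2,3-trimethyl-6-methylidenecyclohexyl]pent-2-en-1-yl}-1,3,2-dioxaborolane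
Conditions: Ni(cod)2 (2.5 mol %), PCy3 (2.5 mol %), HBpin, toluene, rt
Reagents that add atoms: pinacolborane [H]B1OC(C)(C)C(C)(C)O1
Why: Nickel-catalysed 1,4-hydroboration of the s-cis diene puts boron on the terminal CH2 and hydrogen on the inner terminus, giving the (Z)-trisubstituted allylboronate; the isolated 1,1-disubstituted alkene does not react.

Step 8
Reactants: 14 meso-2,3-dimethylbutanedioic acid
Product: 15 cis-3,4-dimethyloxolane-2,5-dione
Conditions: AcCl, reflux
Reagents that add atoms: none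
Why: Cyclodehydration of the meso diacid gives the achiral cis anhydride.

Step 9
Reactants: 15 cis-3,4-dimethyloxolane-2,5-dione
Product: 16 (2S,3R)-4-methoxy-2,3-dimethyl-4-oxobutanoic acid
Conditions: MeOH (10 equiv), (DHQ)2AQN (8 mol %), Et2O, −20 °C
Reagents that add atoms: methanol CO
Why: Cinchona-alkaloid-catalysed desymmetrising methanolysis (general-base catalysis selecting one enantiotopic carbonyl) sets C9 and C10 together; if the sense were opposite, reducing the ester instead of the acid in step 10 gives the same lactone.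

Step 10
Reactants: 16 (2S,3R)-4-methoxy-2,3-dimethyl-4-oxobutanoic acid
Product: 18 (3R,4S)-3,4-dimethyloxolan-2-one, via hydroxy ester 17 (not isolated)
Conditions: BH3·SMe2, THF, −10 °C → rt; then TsOH (cat.), PhMe
Reagents that add atoms: none
Why: Borane reduces the acid chemoselectively over the ester, and acid-catalysed lactonisation fixes the differentiation of the two ends.

Step 11
Reactants: 18 (3R,4S)-3,4-dimethyloxolan-2-one
Product: 19 (3R,4S)-3,4-dimethyloxolan-2-ol
Conditions: i-Bu2AlH, CH2Cl2, −78 °C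
Reagents that add atoms: none
Why: Partial hydride reduction stops at the lactol because the tetrahedral aluminate is stable at low temperature.

Step 12
Reactants: 19 (3R,4S)-3,4-dimethyloxolan-2-ol
Product: 21 (2S)-2,3-dimethylbutan-1-ol, via hydrazone 20 (not isolated)
Conditions: N2H4·H2O, KOH, diethylene glycol, 120 → 200 °C
Reagents that add atoms: none
Why: Wolff–Kishner (Huang-Minlon) reduction of the open hydroxy-aldehyde turns CHO into CH3; the epimerisable α-carbon becomes the non-stereogenic isopropyl carbon, and the retained centre becomes C13.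

Step 13
Reactants: 21 (2S)-2,3-dimethylbutan-1-ol
Product: 22 (2S)-1-iodo-2,3-dimethylbutane
Conditions: I2, PPh3, imidazole, CH2Cl2, 0 °C → rt
Reagents that add atoms: iodine II
Why: Appel-type iodination of the primary alcohol does not involve the stereocentre.

Step 14
Reactants: 22 (2S)-1-iodo-2,3-dimethylbutane
Product: 23 [(2S)-2,3-dimethylbutyl]triphenylphosphonium iodide
Conditions: PPh3, MeCN, 85 °C (sealed tube)
Reagents that add atoms: triphenylphosphine c1ccc(cc1)P(c1ccccc1)c1ccccc1
Why: SN2 quaternisation of the primary iodide gives the Wittig salt.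

Step 15
Reactants: 19 (3R,4S)-3,4-dimethyloxolan-2-ol; 23 [(2S)-2,3-dimethylbutyl]triphenylphosphonium iodide
Product: 25 (2S,3S,4Z,6S)-2,3,6,7-tetramethyloct-4-en-1-ol, via phosphorus ylide 24 (not isolated)
Conditions: KN(SiMe3)2, THF, −78 °C → rt (23 and base 2.2 equiv)
Reagents that add atoms: none
Why: Wittig olefination of the lactol through its open hydroxy-aldehyde joins the C13 arm to the core; alkene geometry is irrelevant because the bond is reduced next.

Step 16
Reactants: 25 (2S,3S,4Z,6S)-2,3,6,7-tetramethyloct-4-en-1-ol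
Product: 26 (2S,3S,6R)-2,3,6,7-tetramethyloctan-1-ol
Conditions: H2 (1 atm), PtO2, EtOAc, rt
Reagents that add atoms: none
Why: Catalytic hydrogenation over platinum, chosen over palladium to limit double-bond migration through the two allylic stereocentres.

Step 17
Reactants: 26 (2S,3S,6R)-2,3,6,7-tetramethyloctan-1-ol
Product: 27 (2S,3S,6R)-1-iodo-2,3,6,7-tetramethyloctane
Conditions: I2, PPh3, imidazole, CH2Cl2, 0 °C → rt
Reagents that add atoms: iodine II
Why: Appel-type iodination activates the primary carbon for chain extension.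

Step 18
Reactants: 27 (2S,3S,6R)-1-iodo-2,3,6,7-tetramethyloctane; 28 trimethyl(prop-1-yn-1-yl)silane
Product: 31 (5R,6S,9R)-5,6,9,10-tetramethylundec-1-yne, via lithiated silylpropyne 29 (not isolated), via silylalkyne 30 (not isolated)
Conditions: n-BuLi, THF, −78 °C; 27, DMPU, −78 °C → rt; then K2CO3, MeOH, rt
Reagents that add atoms: none
Why: SN2 alkylation of the propargylic lithium reagent adds three carbons, and in-flask protodesilylation frees the terminal alkyne.

Step 19
Reactants: 31 (5R,6S,9R)-5,6,9,10-tetramethylundec-1-yne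
Product: 33 (2E,6R,7S,10R)-3,6,7,10,11-pentamethyldodec-2-en-1-ol, via alkenylalane 32 (not isolated)
Conditions: AlMe3, Cp2ZrCl2 (25 mol %), CH2Cl2, 0 °C → rt; then n-BuLi, THF, −78 °C; (CH2O)n, → rt
Reagents that add atoms: trimethylaluminium C[Al](C)C; formaldehyde (as paraformaldehyde) C=O
Why: Negishi zirconium-catalysed syn-carboalumination places Me and Al cis, and hydroxymethylation of the aluminate with retention gives the trisubstituted (E)-allylic alcohol.

Step 20
Reactants: 33 (2E,6R,7S,10R)-3,6,7,10,11-pentamethyldodec-2-en-1-ol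
Product: 34 (2E,6R,7S,10R)-3,6,7,10,11-pentamethyldodec-2-enal
Conditions: MnO2, CH2Cl2, rt
Reagents that add atoms: none
Why: Selective allylic oxidation gives the enal without E/Z isomerisation.

Step 21
Reactants: 34 (2E,6R,7S,10R)-3,6,7,10,11-pentamethyldodec-2-enal; 35 4-methylbenzenesulfonohydrazide
Product: 36 N′-[(1E,2E,6R,7S,10R)-3,6,7,10,11-pentamethyldodec-2-en-1-ylidene]-4-methylbenzenesulfonohydrazide
Conditions: MeOH, 0 °C → rt
Reagents that add atoms: none
Why: Mild hydrazone condensation keeps the (E)-enal geometry that later controls C6.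

Step 22
Reactants: 13 4,4,5,5-tetramethyl-2-{(2Z)-3-methyl-5-[(1S,3S)-2,2,3-trimethyl-6-methylidenecyclohexyl]pent-2-en-1-yl}-1,3,2-dioxaborolane; 36 N′-[(1E,2E,6R,7S,10R)-3,6,7,10,11-pentamethyldodec-2-en-1-ylidene]-4-methylbenzenesulfonohydrazide
Product: 39 (3S,4E,6R,9R,10S,13R)-3,6,9,10,13,14-hexamethyl-3-{2-[(1S,3S)-2,2,3-trimethyl-6-methylidenecyclohexyl]ethyl}pentadeca-1,4-diene (target), via allylated sulfonohydrazide 37 (not isolated), via allylic diazene 38 (not isolated)
Conditions: (S)-3,3′-Ph2-BINOL (15 mol %; the enantiomer that gives Re-face attack on C=N), 4 Å MS, PhMe, 40 °C; then NaOAc·3H2O, 65 °C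
Reagents that add atoms: none
Why: Proposed new method: a chiral-biphenol-catalysed "traceless" allylboration of an enal N-sulfonylhydrazone with a γ,γ-disubstituted (Z)-allylboronate, not yet shown for an all-carbon quaternary centre or an aliphatic β,β-dialkyl enal — the diol activates the boronate and hydrogen-bonds the hydrazone, the allyl unit is delivered through a closed chair to the Re face of C=N with the Z-substituent axial so that C3 forms as S together with a (4S) C–N centre, sulfinate loss then gives an allylic diazene whose suprafacial retro-ene 1,5-hydrogen shift expels N2, moves the alkene to C4=C5 (E, bulky C3 anti) and relays the C4 configuration to C6 (R); the closest known reactions are the biphenol-catalysed traceless Petasis allylation/reductive transposition of enal sulfonylhydrazones with allyl- and crotylboronates and the Myers allylic diazene rearrangement.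

**Compound list**
1 | methyl vinyl ketone | CC(=O)C=C | starting material
2 | vinylmagnesium bromide | C=C[Mg]Br | starting material
3 | 3-methylpenta-1,4-dien-3-ol | C=CC(C)(O)C=C | intermediate
4 | (3E)-5-bromo-3-methylpenta-1,3-diene | C=C/C(C)=C/CBr | intermediate
5 | propanal | CCC=O | starting material
6 | (2S)-2-methyl-5-oxohexanal | O=C[C@@H](C)CCC(C)=O | intermediate (not isolated)
7 | (4S)-4-methylcyclohex-2-en-1-one | O=C1C=C[C@@H](C)CC1 | intermediate
8 | lithium (3R,4S)-3,4-dimethylcyclohex-1-en-1-olate | [Li]OC1=C[C@H](C)[C@@H](C)CC1 | intermediate (not isolated)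
9 | (4S)-3,4-dimethylcyclohex-2-en-1-one | O=C1C=C(C)[C@@H](C)CC1 | intermediate
10 | lithium (4S)-3,3,4-trimethylcyclohex-1-en-1-olate | [Li]OC1=CC(C)(C)[C@@H](C)CC1 | intermediate (not isolated)
11 | (2R,4S)-3,3,4-trimethyl-2-[(2E)-3-methylpenta-2,4-dien-1-yl]cyclohexan-1-one | C=C/C(C)=C/C[C@H]1C(=O)CC[C@H](C)C1(C)C | intermediate
12 | (1S,3S)-2,2,3-trimethyl-6-methylidene-1-[(2E)-3-methylpenta-2,4-dien-1-yl]cyclohexane | C=C/C(C)=C/C[C@H]1C(=C)CC[C@H](C)C1(C)C | intermediate
13 | 4,4,5,5-tetramethyl-2-{(2Z)-3-methyl-5-[(1S,3S)-2,2,3-trimethyl-6-methylidenecyclohexyl]pent-2-en-1-yl}-1,3,2-dioxaborolane | CC1(C)OB(C/C=C(/C)CC[C@H]2C(=C)CC[C@H](C)C2(C)C)OC1(C)C | intermediate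
14 | meso-2,3-dimethylbutanedioic acid | OC(=O)[C@@H](C)[C@@H](C)C(O)=O | starting material
15 | cis-3,4-dimethyloxolane-2,5-dione (meso) | O=C1[C@@H](C)[C@@H](C)C(=O)O1 | intermediate
16 | (2S,3R)-4-methoxy-2,3-dimethyl-4-oxobutanoic acid | OC(=O)[C@@H](C)[C@@H](C)C(=O)OC | intermediate
17 | methyl (2R,3S)-4-hydroxy-2,3-dimethylbutanoate | OC[C@@H](C)[C@@H](C)C(=O)OC | intermediate (not isolated)
18 | (3R,4S)-3,4-dimethyloxolan-2-one | O1C[C@@H](C)[C@@H](C)C1=O | intermediate
19 | (3R,4S)-3,4-dimethyloxolan-2-ol (anomer mixture) | O1C[C@@H](C)[C@@H](C)C1O | intermediate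
20 | (2S,3R)-4-hydrazinylidene-2,3-dimethylbutan-1-ol | OC[C@@H](C)[C@@H](C)C=NN | intermediate (not isolated)
21 | (2S)-2,3-dimethylbutan-1-ol | OC[C@@H](C)C(C)C | intermediate
22 | (2S)-1-iodo-2,3-dimethylbutane | IC[C@@H](C)C(C)C | intermediate
23 | [(2S)-2,3-dimethylbutyl]triphenylphosphonium iodide | [I-].C([C@@H](C)C(C)C)[P+](c1ccccc1)(c1ccccc1)c1ccccc1 | intermediate
24 | [(2S)-2,3-dimethylbutylidene]triphenylphosphorane | C(=P(c1ccccc1)(c1ccccc1)c1ccccc1)[C@@H](C)C(C)C | intermediate (not isolated)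
25 | (2S,3S,4Z,6S)-2,3,6,7-tetramethyloct-4-en-1-ol | OC[C@@H](C)[C@@H](C)/C=C\[C@@H](C)C(C)C | intermediate
26 | (2S,3S,6R)-2,3,6,7-tetramethyloctan-1-ol | OC[C@@H](C)[C@@H](C)CC[C@@H](C)C(C)C | intermediate
27 | (2S,3S,6R)-1-iodo-2,3,6,7-tetramethyloctane | IC[C@@H](C)[C@@H](C)CC[C@@H](C)C(C)C | intermediate
28 | trimethyl(prop-1-yn-1-yl)silane | CC#C[Si](C)(C)C | starting material
29 | (3-lithioprop-1-yn-1-yl)trimethylsilane | [Li]CC#C[Si](C)(C)C | intermediate (not isolated)
30 | trimethyl[(5R,6S,9R)-5,6,9,10-tetramethylundec-1-yn-1-yl]silane | C[Si](C)(C)C#CCC[C@@H](C)[C@@H](C)CC[C@@H](C)C(C)C | intermediate (not isolated)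
31 | (5R,6S,9R)-5,6,9,10-tetramethylundec-1-yne | C#CCC[C@@H](C)[C@@H](C)CC[C@@H](C)C(C)C | intermediate
32 | dimethyl[(1E,5R,6S,9R)-2,5,6,9,10-pentamethylundec-1-en-1-yl]alumane | C[Al](C)/C=C(\C)CC[C@@H](C)[C@@H](C)CC[C@@H](C)C(C)C | intermediate (not isolated)
33 | (2E,6R,7S,10R)-3,6,7,10,11-pentamethyldodec-2-en-1-ol | OC/C=C(\C)CC[C@@H](C)[C@@H](C)CC[C@@H](C)C(C)C | intermediate
34 | (2E,6R,7S,10R)-3,6,7,10,11-pentamethyldodec-2-enal | O=C/C=C(\C)CC[C@@H](C)[C@@H](C)CC[C@@H](C)C(C)C | intermediate
35 | 4-methylbenzenesulfonohydrazide | Cc1ccc(cc1)S(=O)(=O)NN | starting material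
36 | N′-[(1E,2E,6R,7S,10R)-3,6,7,10,11-pentamethyldodec-2-en-1-ylidene]-4-methylbenzenesulfonohydrazide | Cc1ccc(cc1)S(=O)(=O)N/N=C/C=C(\C)CC[C@@H](C)[C@@H](C)CC[C@@H](C)C(C)C | intermediate
37 | N′-{(3S,4S,5E,9R,10S,13R)-3-ethenyl-3,6,9,10,13,14-hexamethyl-1-[(1S,3S)-2,2,3-trimethyl-6-methylidenecyclohexyl]pentadec-5-en-4-yl}-4-methylbenzenesulfonohydrazide | Cc1ccc(cc1)S(=O)(=O)NN[C@@H](/C=C(\C)CC[C@@H](C)[C@@H](C)CC[C@@H](C)C(C)C)[C@](C)(C=C)CC[C@H]1C(=C)CC[C@H](C)C1(C)C | intermediate (not isolated)
38 | {(3S,4S,5E,9R,10S,13R)-3-ethenyl-3,6,9,10,13,14-hexamethyl-1-[(1S,3S)-2,2,3-trimethyl-6-methylidenecyclohexyl]pentadec-5-en-4-yl}diazene | N=N[C@@H](/C=C(\C)CC[C@@H](C)[C@@H](C)CC[C@@H](C)C(C)C)[C@](C)(C=C)CC[C@H]1C(=C)CC[C@H](C)C1(C)C | intermediate (not isolated)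
39 | (3S,4E,6R,9R,10S,13R)-3,6,9,10,13,14-hexamethyl-3-{2-[(1S,3S)-2,2,3-trimethyl-6-methylidenecyclohexyl]ethyl}pentadeca-1,4-diene | C=C[C@@](C)(/C=C/[C@H](C)CC[C@@H](C)[C@@H](C)CC[C@@H](C)C(C)C)CC[C@H]1C(=C)CC[C@H](C)C1(C)C | target

**Step count**
Total: 22 steps. Longest linear sequence: 15 steps (8 → 22, through 14–19, the C13 arm 21–23, and 25–36). The ring branch is steps 3–7 (with 1–2 for bromide 4) before the final coupling.

**Steps most likely to fail, with fallbacks**

Step 22 (the proposed new reaction). Risks are slow addition to the conjugated hydrazone (or its cyclisation to a pyrazoline), and an unexpected relative sense between C4 and C3 if the hydrazone does not react through the aldehyde-like chair. The fallback uses only known chemistry, sets out from enal 34 and boronate 13, and returns at 39. Enal 34 is reduced with Hantzsch ester and the morpholinium salt of (R)-TRIP (iminium transfer hydrogenation, as for citral to citronellal) to (3R,6R,7S,10R)-3,6,7,10,11-pentamethyldodecanal F1, which fixes C6 independently. Chiral-phosphoric-acid-catalysed allylboration of F1 with 13 ((R)-TRIP, toluene, −30 °C, Re-face attack through the usual aldehyde chair) gives (3S,4S,6R,9R,10S,13R)-3-ethenyl-3,6,9,10,13,14-hexamethyl-1-[(1S,3S)-2,2,3-trimethyl-6-methylidenecyclohexyl]pentadecan-4-ol F2. Its carbinol has hydrogens only on the C5 side, so syn-dehydration with Burgess reagent (PhMe, 70 °C) gives the (E)-C4=C5 alkene of 39.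

Step 5. The cuprate may add slowly to the hindered enone, the enolate may alkylate poorly or at oxygen, and the C2 centre could epimerise. The fallback sets out from 9 and returns at 12. The same cuprate enolate 10 is trapped with PhNTf2 to give (4S)-3,3,4-trimethylcyclohex-1-en-1-yl trifluoromethanesulfonate F3. Stille coupling with Bu3SnCH2OH (Pd(PPh3)4, LiCl, dioxane, 100 °C) gives [(4S)-3,3,4-trimethylcyclohex-1-en-1-yl]methanol F4. Vinyl transfer from ethyl vinyl ether (Hg(OAc)2 cat.) gives (4S)-1-[(ethenyloxy)methyl]-3,3,4-trimethylcyclohex-1-ene F5, and its Claisen rearrangement at 190 °C forms the C1′ centre and the exocyclic methylene in one suprafacial event, giving 2-[(1S,3S)-2,2,3-trimethyl-6-methylidenecyclohexyl]acetaldehyde F6 with no epimerisable ketone. Wittig reaction with Ph3P=C(CH3)CHO gives (2E)-2-methyl-4-[(1S,3S)-2,2,3-trimethyl-6-methylidenecyclohexyl]but-2-enal F7, and methylenation with Ph3P=CH2 gives triene 12.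

Step 15. The open hydroxy-aldehyde of lactol 19 can epimerise at its α-carbon (the future C10) under the basic ylide, and the reaction uses an excess of the valuable salt 23. The fallback replaces the olefination with an sp3–sp3 coupling, sets out from 16 and 22, returns at 26 and also removes step 16. The lithium salt of 16 is reduced at the ester with LiBH4 and lactonised to the antipodal lactone (3S,4R)-3,4-dimethyloxolan-2-one F8. Ring opening with Me3SiI then EtOH gives ethyl (2S,3R)-4-iodo-2,3-dimethylbutanoate F9. Iodide 22 is converted with Mg into [(2S)-2,3-dimethylbutyl]magnesium iodide F10, which is coupled with F9 under Li2CuCl4 catalysis (THF–NMP, −20 °C) to ethyl (2S,3S,6R)-2,3,6,7-tetramethyloctanoate F11. LiAlH4 reduction gives alcohol 26.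

**Further compounds**
F1 | step 22 | (3R,6R,7S,10R)-3,6,7,10,11-pentamethyldodecanal | O=CC[C@H](C)CC[C@@H](C)[C@@H](C)CC[C@@H](C)C(C)C
F2 | step 22 | (3S,4S,6R,9R,10S,13R)-3-ethenyl-3,6,9,10,13,14-hexamethyl-1-[(1S,3S)-2,2,3-trimethyl-6-methylidenecyclohexyl]pentadecan-4-ol | O[C@@H](C[C@H](C)CC[C@@H](C)[C@@H](C)CC[C@@H](C)C(C)C)[C@](C)(C=C)CC[C@H]1C(=C)CC[C@H](C)C1(C)C
F3 | step 5 | (4S)-3,3,4-trimethylcyclohex-1-en-1-yl trifluoromethanesulfonate | FC(F)(F)S(=O)(=O)OC1=CC(C)(C)[C@@H](C)CC1
F4 | step 5 | [(4S)-3,3,4-trimethylcyclohex-1-en-1-yl]methanol | OCC1=CC(C)(C)[C@@H](C)CC1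
F5 | step 5 | (4S)-1-[(ethenyloxy)methyl]-3,3,4-trimethylcyclohex-1-ene | C=COCC1=CC(C)(C)[C@@H](C)CC1
F6 | step 5 | 2-[(1S,3S)-2,2,3-trimethyl-6-methylidenecyclohexyl]acetaldehyde | O=CC[C@H]1C(=C)CC[C@H](C)C1(C)C
F7 | step 5 | (2E)-2-methyl-4-[(1S,3S)-2,2,3-trimethyl-6-methylidenecyclohexyl]but-2-enal | O=C/C(C)=C/C[C@H]1C(=C)CC[C@H](C)C1(C)C
F8 | step 15 | (3S,4R)-3,4-dimethyloxolan-2-one | O=C1[C@@H](C)[C@@H](C)CO1
F9 | step 15 | ethyl (2S,3R)-4-iodo-2,3-dimethylbutanoate | CCOC(=O)[C@@H](C)[C@@H](C)CI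
F10 | step 15 | [(2S)-2,3-dimethylbutyl]magnesium iodide | I[Mg]C[C@@H](C)C(C)C
F11 | step 15 | ethyl (2S,3S,6R)-2,3,6,7-tetramethyloctanoate | CCOC(=O)[C@@H](C)[C@@H](C)CC[C@@H](C)C(C)C
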